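Colleague, you want a quick number and suspect the flask is merely slow, so that warming will carry it on. I read it otherwise.

| flask | starting material | second substrate | capture agent | free catalyst | temperature | remark | time |
|---|---|---|---|---|---|---|---|
| teal | 18 mM | 1 equiv | 0.36 mM | 0.38 mol% | 25 °C | the very flask that is asked about, followed so far |  |
| violet | 18 mM | 1 equiv | 0.36 mM | 0.38 mol% | 10 °C | run made earlier |  |
| flask | 18 mM | 1.00 equiv | 0.360 mM | 0.38 mol% | 25 °C |  | 8.0 d |

- teal (time / d: target / %): 0.625: 18; 1.25: 28; 2.08: 30; 3.00: 35; 4.00: 36; 5.00: 40
- violet (time / d: target / %): 1.25: 4; 2.50: 15; 4.00: 17; 6.00: 17; 8.00: 22; 10.0: 19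

(scatter of a reading: 2 percentage points)

- summer: at 8.0 d take out 90% of the target then present, then wait 8.0 d
- dawn: change nothing and wait 8.0 d more
- autumn: at 8.0 d raise the temperature by 10 K, then wait 8.0 d
- spring: at 8.0 d add free catalyst, 50.0% of the amount charged, then wait 8.0 d

- removed target is counted in
- the numbers in the tables scatter with a standard deviation of 2 percentage points
- additions bring no volume worth counting

1. target, in percent of the starting material first charged, at 8.0 d
2. the option that brings most further target ("none" if no option brings more than 2 percentage points) (summer / dawn / autumn / spring / none)
3. target present, with what was taken out counted in, in percent of the starting material first charged, after dawn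
4. target present, with what was taken out counted in, in percent of the starting material first charged, after spring

The mean of the last 3 teal readings is 37.0%, and the first reading, 18% at 0.625 d, is already half of it. The asked time is 12.8 such spans. Yet by subtraction 63.0% of the starting material stands unreacted in the teal run, so I read the stop as no shortage of it: control has, I think, passed from how fast the catalyst turns to how long it lasts. So I divide target by catalyst:

Y = 37.0% / 0.38 mol% = 97.4

This yield per catalyst, the turnover number, is the target one catalyst makes in its life. The violet run, with the same charges at 10 °C, stands lower, its last 3 readings averaging 19.3%, so cold costs yield and not merely speed. I read the teal catalyst's life as over by the asked time, so I expect less than 2 percentage points from waiting, warming or taking out target. Added catalyst should bring its own yield.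

The catalyst charged comes to 0.0684 mM, and capture agent stands at 5.26 to one over it. I assume one capture agent takes one catalyst, and that Y goes inversely with mean c(capture agent). The first batch then meets a mean c(capture agent) of 0.326 mM, and the added batch meets 0.274 mM:

Y(added) = Y · 0.326 mM / 0.274 mM = 116

gain = 50.0% · 0.38 mol% · Y(added) = 22 points

I commit to 37.0% now, the same after dawn, 59.0% after spring, and spring as best.

The forecast, reading "the catalyst dying", gives 40% now, 41% after dawn and 52% after spring, best spring, so mine stands higher on spring.

The flask gives 38.7% now, 38.8% after dawn and 60.6% after spring, best spring.

    starting material + free catalyst ⇌ catalyst intermediate A (K = 81.0 /M, k = 32800 /M/h, Ea = 55.0 kJ/mol, ΔH = −89.0 kJ/mol)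
    catalyst intermediate A → free catalyst + target (k = 7.78 /h, Ea = 81.0 kJ/mol)
    second substrate + free catalyst ⇌ catalyst intermediate B (K = 44.0 /M, k = 6330 /M/h, Ea = 60.0 kJ/mol, ΔH = 21.0 kJ/mol)
    catalyst intermediate B → free catalyst + second product (k = 54.2 /h, Ea = 88.0 kJ/mol)
    catalyst intermediate A + capture agent → trapped intermediate (k = 204 /M/h, Ea = 41.0 kJ/mol)
    catalyst intermediate A → spent catalyst (k = 0.00908 /h, Ea = 105 kJ/mol)
    (constants at 25 °C)

In this flask at 8.00 d, catalyst intermediate A goes on to free catalyst and target 130 times as fast as capture agent turns it into trapped intermediate. The yield per catalyst from the result is 102, and trapped intermediate then holds 87.9% of the catalyst charged. For the neighbour with 1.4 mM of capture agent, the same reckoning from Y gives 8.83% of target, and that neighbour flask gives 10.3%.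

The readings were computed with constants of no real substance.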